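## Structural features

The target is a C30 spiro[4.5]decane: a cyclopentanol and a cyclohexane share one quaternary carbon. On the six-membered ring the spiro carbon lies between a tertiary carbinol carbon (CH3, OH) and a methine carrying a 3-hydroxypropyl chain. The next ring carbon is the ring end of an exocyclic tetrasubstituted enal, C=C(CH3)CHO, with the formyl group on the side of the ring CH2 (E). On the five-membered ring the spiro carbon is bonded to the CH–OH carbon, whose neighbour is a methine carrying the first carbon of a triene; that carbon also bears CH2OH, and the triene ends in a 2-substituted diene with a 4-methylpent-3-enyl tail. Five stereocentres are contiguous (tertiary carbinol, spiro carbon, chain-bearing methine, CH–OH, alkenyl-bearing methine) and three double bonds have fixed geometry. The enal has γ-hydrogens on the adjacent stereocentre (E/Z drift or epimerisation with base), the allylic alcohol on the triene ionises easily, and an aldehyde on the spiro carbon β to a free tertiary alcohol can undergo retro-aldol cleavage. The real difficulties are the quaternary spiro carbon, hemmed in on three sides, and the geometry of the tetrasubstituted alkene, whose two ring-side substituents (CH2 and CH) differ little. The key step exploits the cyclopentane CH–OH next to the spiro carbon and the adjacent ring CH bearing an alkene with a CH2O substituent: this is what an aldehyde on the spiro carbon leaves behind when it adds to a trisubstituted alkene of a side chain in a carbonyl-ene reaction.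

## Logic of the disconnections

41 ⇒ 40 ⇒ 39 ⇒ 38. No skeletal bond is cut; only C–O bonds (one acetyl, three silyl groups) and the oxidation level of the enal carbon change. The two allylic primary alcohols are told apart by carrying one as an acetate and the other as a silyl ether, so that after fluoride treatment only one allylic hydroxyl is free for MnO2. This keeps the enal out of every C–C bond-forming step. The forward steps must remove silicon without moving the acetate and cleave the acetate without enolising the enal.

38 ⇒ 37. The cyclopentane bond between the CH–OH carbon and the alkenyl-bearing CH is cut. Its formation by a carbonyl-ene reaction creates the ring, both cyclopentane stereocentres and the conjugated triene in one operation. The spirocycle is reduced to a cyclohexane whose quaternary carbon carries CHO and a linear skipped-tetraene chain. The forward step needs hydrogen transfer from the doubly allylic CH2, the OH cis to the alkenyl group, one face at the aldehyde, and a tertiary alcohol that cannot fragment.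

37 ⇒ 36 ⇒ 35 ⇒ 34. Only oxidation levels and an acetyl group change: the aldehyde and the acetoxymethyl group are traced to two methyl esters. Esters are what the C–C bond-forming steps deliver (carbonylation on the ring, olefination in the chain). The demand is to distinguish two primary alcohols in 35; one is allylic and open, the other neopentylic between two fully substituted carbons.

34 ⇒ 25 + 33. The trisubstituted C=C of the side chain is cut. It is the natural joint between the ring part and the dienyl part, and a Still–Gennari olefination fixes its geometry (ester cis to the ring-bearing chain). The C16 side chain is divided into three carbons on the ring and thirteen in the phosphonate. The forward step must be Z-selective with an α-branched phosphonate.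

33 ⇒ 31 + 32; 31 ⇒ 30 ⇒ 29 ⇒ 27 + 28; 27 ⇒ 26. The bond α to phosphorus and the central diene C–C bond are cut. This reduces the dienyl part to a commercial methyl ketone, methyl acrylate and the commercial phosphonoacetate. The Heck step must give the E-dienoate, and the allylic bromide must react by direct substitution.

25 ⇒ 24 ⇒ 22; 22 ⇒ 20 + 21. The allyl group stands for the propanal arm, and the C1–allyl bond is cut, so the quaternary carbon arises by allylation of an ester enolate. This is done only after C5 has become sp2: the C6 chain is then forced axial and, with the cis C2 silyloxy group, screens one face. The forward step must outrun β-elimination of the silyloxy group.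

20 ⇒ 19 ⇒ 17; 17 ⇒ 15 + 16; 15 ⇒ 14. The allylic C–O bond and the C4–H bond are removed as a formal 1,4-addition to a diene, and the diene is cut at the C5–isopropenyl bond. A 1,4-hydroboration through an s-cis diene complex places CH2O and C4 on the same side of the new tetrasubstituted alkene by mechanism; direct allylic oxidation of an isopropenyl group cannot do this. The demands are regioselective enolisation of 14 towards C4 and clean 1,4-addition on a hindered diene.

14 ⇒ 11. The C5 carbonyl is traced back to the isopropenyl group of the terpene. That group first steers the additions at C3 and C6, and is then excised in one operation. No other alkene may be present at this stage.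

11 ⇒ 7 + 8. The C6–CH2 bond is cut: conjugate addition of the complete three-carbon chain, anti to the C5 isopropenyl group, sets C6. The ester enolate must be trapped before it expels the C2 silyloxy group.

7 ⇒ 6 ⇒ 5. The C1–CO2CH3 bond is cut (carbonylation of an enol triflate). This installs the one-carbon unit on C1 without ever placing a carbanion next to an epoxide.

5 ⇒ 4 ⇒ 3 ⇒ 2 ⇒ 1. The C2–O bond is traced to a nucleophilic epoxidation of the enone, opened by hydride at C3. The oxygen must enter anti to the isopropenyl group and hydride must attack the less substituted epoxide carbon.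

## Other disconnections considered

Alternative 1: The cut is the C5–C6 bond of the cyclohexane plus a second bond closing a sacrificial methylcyclohexene, whose double bond is later cleaved to release the three-carbon chain at C6 and an acetyl group at C5. The forward key step is a thermal intramolecular Diels–Alder reaction of triene A2 (vinyl group on the future spiro carbon, 2-methylbutadienyl unit four atoms away) to the tricyclic adduct A1.
- In its favour: two C–C bonds, the cyclohexane and the C6 stereocentre arise without any carbanion at the congested quaternary carbon, and a single ozonolysis would unveil both ring substituents. On ring construction it is the better plan in step count.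
- Against it: A2 already contains the spiro carbon and the adjacent fully substituted carbinol, which would have to be made on the cyclopentane without a six-ring template. Endo/exo and facial selectivity with a tether carrying two fully substituted carbons is hard to predict. The cyclopentane in A1 carries only a silyloxy group, so the branched trienyl substituent would have to be attached afterwards at an unactivated CH2 (oxidation, α-functionalisation, stereoselective reduction). The C5 acetyl would still need a one-carbon homologation to the tetrasubstituted enal with no control of geometry.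
- Comparison: the chosen plan builds the cyclopentane last, with its substituent and both stereocentres in one step, and fixes the alkene geometry mechanistically. Alternative 1 is shorter up to the carbocyclic core and longer after it.

Alternative 2: The cut is the bond from the spiro carbon to the C(CH3)OH carbon. The forward key step is conjugate reduction of the cyclopentenone A4 by [(Ph3P)CuH]6, with aldol closure of the resulting copper enolate onto the pendant methyl ketone to give the spiro ketol A3.
- In its favour: the spiro quaternary carbon and the tertiary alcohol form together under neutral conditions. A chelated chair transition state should place the hydroxyl cis to the cyclopentanone carbonyl, which is the relationship required. The two ketones of A3 are useful handles. For the C1–C2 pair this is more step-economic than the epoxidation, reduction, carbonylation and allylation sequence of the chosen plan, and mechanistically equal in reliability.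
- Against it: the C6 stereocentre of A4 lies between a ketone and an enone α-carbon and would be configurationally labile, yet it is the only element that relays absolute configuration. The β-hydroxy ketone A3 is open to retro-aldol with base. The cyclopentanone must still receive the trienyl group at its α-CH2 and be reduced cis. Olefination of the C5 ketone to the tetrasubstituted enal (Horner–Wadsworth–Emmons type) has no reliable geometric control.
- Comparison: the chosen plan secures C6 from the chiral pool and the alkene geometry by 1,4-hydroboration, at the price of more steps.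

Alternative 3: The cut is the bond from the spiro carbon to the CH2 that becomes the cyclopentane carbinol carbon. The forward key step treats the bromomethylsilyl ether A6 with Bu3SnH and AIBN; the α-silyl radical adds 5-exo to the enone β-carbon to give the cis-fused oxasilolane ketone A5.
- In its favour: the tether from the tertiary oxygen forces the new CH2 cis to that oxygen. This control of the quaternary centre is better than the substrate-controlled enolate allylation of the chosen plan. Tamao oxidation would give the CH2OH needed for the aldehyde, and the C5 ketone remains.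
- Against it: radical attack on the fully substituted β-carbon of a tetrasubstituted enone is slow and competes with premature reduction. Stoichiometric tin is needed, and the single stereocentre of A6 would have to come from an asymmetric step. After A5 the cyclopentane must still be closed between the two oxidised arms and the trienyl chain attached; no provision for either exists. The C5 ketone again needs an olefination of uncontrolled geometry.
- Comparison: Alternative 3 is superior on the configuration of the quaternary carbon, comparable in length up to the cyclohexane, and weaker on the cyclopentane, the triene and the enal.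

Key step: step 25

Remarks on the chemistry:
- Ring carbons are numbered as in carvone throughout: C1 former carbonyl and later spiro carbon, C2 methyl-bearing carbon, C5 isopropenyl-bearing carbon, C6 between C1 and C5. TBS = tert-butyldimethylsilyl, TES = triethylsilyl, pin = pinacolato.
- Assumption: the side chain on C1 counts sixteen carbons (three from the allyl group, thirteen from phosphonate 33). Its dienyl part is built from 6-methylhept-5-en-2-one, because myrcene cannot be functionalised cleanly at the terminal carbon of its diene with the diene left intact.
- A carbanion at C1 cannot coexist with a C2–C3 epoxide (β-elimination), so the epoxide is reduced before any enolate is formed at C1. The tertiary alcohol is carried as the TES ether, which is sturdier and less chelating than a trimethylsilyl ether.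

## Route

Step 1
Reactants: 1 (S)-carvone
Product: 2 trans-2,3-epoxide of carvone (oxirane oxygen on the ring face opposite to the C5 isopropenyl group)
Conditions: 30% aq. H2O2, NaOH (cat.), MeOH, 0 °C
Reagents that add atoms: hydrogen peroxide, OO
Why: Weitz–Scheffer nucleophilic epoxidation of the enone; hydroperoxide adds axially to C3 of the half-chair on the face away from the pseudo-equatorial isopropenyl group, so C2 and C3 are set with oxygen trans to C5.

Step 2
Reactants: 2 trans-2,3-epoxide of carvone
Product: 3 2-methyl-5-isopropenylcyclohexane-1,2-diol (C2 hydroxyl anti to isopropenyl; C1 carbinol as an epimer mixture)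
Conditions: LiAlH4, Et2O, 0 °C → rt; aq. potassium sodium tartrate
Reagents that add atoms: none
Why: LiAlH4 reduces the ketone and opens the epoxide by hydride attack at the less substituted C3, so the C2–O bond and its configuration are untouched; the C1 carbinol configuration is irrelevant because it is oxidised in step 3.

Step 3
Reactants: 3 2-methyl-5-isopropenylcyclohexane-1,2-diol
Product: 4 2-hydroxy-2-methyl-5-isopropenylcyclohexan-1-one (C2 hydroxyl anti to isopropenyl)
Conditions: 2-iodoxybenzoic acid (IBX), DMSO, rt
Reagents that add atoms: none
Why: IBX oxidises the secondary alcohol of a 1,2-diol to the ketone without glycol cleavage; the tertiary alcohol and the alkene do not react.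

Step 4
Reactants: 4 2-hydroxy-2-methyl-5-isopropenylcyclohexan-1-one
Product: 5 2-methyl-5-isopropenyl-2-(triethylsilyloxy)cyclohexan-1-one
Conditions: Et3SiOTf, 2,6-lutidine, CH2Cl2, −78 → 0 °C
Reagents that add atoms: triethylsilyl trifluoromethanesulfonate, CC[Si](CC)(CC)OS(=O)(=O)C(F)(F)F
Why: Silyl triflate silylation of a hindered tertiary alcohol; the TES ether withstands the enolate, organometallic and Lewis-acid steps that follow and later blocks retro-aldol cleavage.

Step 5
Reactants: 5 2-methyl-5-isopropenyl-2-(triethylsilyloxy)cyclohexan-1-one
Product: 6 enol triflate of 5 (C1=C6 double bond, triflate on C1)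
Conditions: KN(SiMe3)2, THF, −78 °C; PhNTf2
Reagents that add atoms: N-phenylbis(trifluoromethanesulfonimide), FC(F)(F)S(=O)(=O)N(c1ccccc1)S(=O)(=O)C(F)(F)F
Why: Only C6 carries α-hydrogens, so the enolate forms regiospecifically and is trapped on oxygen (enol triflate synthesis).

Step 6
Reactants: 6 enol triflate of 5
Product: 7 methyl 2-methyl-5-isopropenyl-2-(triethylsilyloxy)cyclohex-6-ene-1-carboxylate (C1=C6 enoate; silyloxy anti to isopropenyl)
Conditions: Pd(OAc)2 (5 mol %), PPh3, CO (1 atm), MeOH, Et3N, DMF, 60 °C
Reagents that add atoms: carbon monoxide, [C-]#[O+]; methanol, CO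
Why: Palladium-catalysed alkoxycarbonylation of an enol triflate (oxidative addition to zerovalent palladium, CO insertion, methanolysis); it puts the future aldehyde carbon on C1 without a carbanion next to oxygenated C2.

Step 7
Reactants: 7 methyl 2-methyl-5-isopropenyl-2-(triethylsilyloxy)cyclohex-6-ene-1-carboxylate; 8 (3-bromopropoxy)(tert-butyl)dimethylsilane
Product: 11 methyl 6-[3-(TBS-oxy)propyl]-2-methyl-5-isopropenyl-2-(triethylsilyloxy)cyclohexane-1-carboxylate (C6 chain anti to isopropenyl; C1 epimers), via alkylmagnesium bromide 9 (not isolated), via trimethylsilyl ketene acetal 10 (not isolated)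
Conditions: 8, Mg, THF, rt; then CuBr·SMe2 (10 mol %), Me3SiCl, DMPU, 7, THF, −78 → −40 °C; aq. NH4Cl
Reagents that add atoms: none
Why: Copper-catalysed, Me3SiCl-accelerated conjugate addition of a Grignard reagent to an enoate; the alkyl group enters C6 axially, anti to the adjacent C5 isopropenyl group, which places the chain trans to C5 and therefore cis to the C2 silyloxy group. Silyl trapping of the ester enolate prevents loss of the C2 silyloxy group, and C1 is left as a mixture because it is set in step 13.

Step 8
Reactants: 11 methyl 6-[3-(TBS-oxy)propyl]-2-methyl-5-isopropenyl-2-(triethylsilyloxy)cyclohexane-1-carboxylate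
Product: 14 methyl 6-[3-(TBS-oxy)propyl]-2-methyl-5-oxo-2-(triethylsilyloxy)cyclohexane-1-carboxylate (C6 chain syn to the C2 silyloxy group; C1 epimers), via methoxy hydroperoxide 12 (not isolated), via TEMPO alkoxyamine 13 (not isolated)
Conditions: O3, MeOH, −78 °C; FeSO4·7H2O, TEMPO, −78 °C → rt; then mCPBA, CH2Cl2, 0 °C
Reagents that add atoms: TEMPO (2,2,6,6-tetramethylpiperidin-1-oxyl), CC1(C)CCCC(C)(C)N1[O]
Why: Oxodealkenylation: Criegee ozonolysis in methanol, reductive O–O cleavage by divalent iron, β-scission to the C5 radical, capture by TEMPO and peracid oxidation of the alkoxyamine to the ketone. The isopropenyl group is removed once it has steered C2, C3 and C6; the near-neutral conditions leave C6 untouched and no other alkene is present.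

Step 9
Reactants: 14 methyl 6-[3-(TBS-oxy)propyl]-2-methyl-5-oxo-2-(triethylsilyloxy)cyclohexane-1-carboxylate
Product: 15 C4=C5 enol triflate of 14 (triflate on C5)
Conditions: KN(SiMe3)2, THF, −78 °C; PhNTf2
Reagents that add atoms: N-phenylbis(trifluoromethanesulfonimide), FC(F)(F)S(=O)(=O)N(c1ccccc1)S(=O)(=O)C(F)(F)F
Why: Kinetic deprotonation by a bulky amide takes a C4 methylene hydrogen rather than the hindered C6 methine or the less acidic ester α-hydrogen; O-triflation fixes the less substituted enolate.

Step 10
Reactants: 15 C4=C5 enol triflate of 14; 16 isopropenylboronic acid pinacol ester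
Product: 17 methyl 6-[3-(TBS-oxy)propyl]-2-methyl-5-isopropenyl-2-(triethylsilyloxy)cyclohex-4-ene-1-carboxylate (2-substituted 1,3-diene)
Conditions: Pd(PPh3)4 (5 mol %), aq. K3PO4, 1,4-dioxane, 60 °C
Reagents that add atoms: none
Why: Suzuki–Miyaura coupling of an enol triflate with an alkenylboronate; it returns the three-carbon unit to C5, now as part of a conjugated diene.

Step 11
Reactants: 17 diene ester
Product: 19 allylic alcohol with exocyclic C5=C(CH3)CH2OH (CH2OH syn to C4 and CH3 syn to C6; E), via allylboronate 18 (not isolated)
Conditions: Ni(cod)2 (5 mol %), PCy3 (5 mol %), pinacolborane, toluene, rt; then NaOH, H2O2, THF–H2O, 0 °C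
Reagents that add atoms: hydrogen peroxide, OO
Why: Nickel-catalysed 1,4-hydroboration of a 1,3-diene: the diene binds zerovalent nickel in its s-cis form, hydrogen goes to the ring terminus C4 and boron to the unsubstituted CH2 terminus. CH2B and C4 therefore end on the same side of the new tetrasubstituted double bond, and oxidation with retention gives the E-allylic alcohol.

Step 12
Reactants: 19 allylic alcohol
Product: 20 TBS ether of 19
Conditions: t-BuMe2SiCl, imidazole, DMF, rt
Reagents that add atoms: tert-butyldimethylsilyl chloride, CC(C)(C)[Si](C)(C)Cl
Why: Standard silylation of a primary alcohol; the silyl ether keeps this allylic oxygen distinct from the one that will later be acetylated.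

Step 13
Reactants: 20 TBS ether of 19; 21 allyl bromide
Product: 22 methyl 1-allyl-6-[3-(TBS-oxy)propyl]-5-[(E)-1-(TBS-oxy)propan-2-ylidene]-2-methyl-2-(triethylsilyloxy)cyclohexane-1-carboxylate (allyl anti to both the C6 chain and the C2 silyloxy group)
Conditions: LiN(i-Pr)2, THF–DMPU, −78 → −40 °C; then 21, −78 °C
Reagents that add atoms: none
Why: Allylation of an ester enolate creates the quaternary centre. Allylic strain against the exocyclic alkene methyl and the enolate forces the C6 chain axial, and the cis C2 silyloxy group is axial on the same face, so allyl bromide attacks C1 axially from the open opposite face. Low temperature and a fast electrophile are chosen to outrun β-elimination of the silyloxy group.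

Step 14
Reactants: 22 quaternary allyl ester
Product: 24 methyl 1-(3-hydroxypropyl) analogue of 22, via B-alkyl-9-BBN adduct 23 (not isolated)
Conditions: 9-BBN, THF, 0 °C → rt; then NaOH, H2O2, 0 °C
Reagents that add atoms: hydrogen peroxide, OO
Why: Anti-Markovnikov hydroboration–oxidation of the monosubstituted alkene; the tetrasubstituted alkene and the hindered ester are inert to 9-BBN.

Step 15
Reactants: 24 primary alcohol
Product: 25 methyl 1-(3-oxopropyl) analogue of 22 (aldehyde)
Conditions: Dess–Martin periodinane, NaHCO3, CH2Cl2, 0 °C → rt
Reagents that add atoms: none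
Why: Dess–Martin oxidation of a primary alcohol to the aldehyde under buffered, non-epimerising conditions.

Step 16
Reactants: 26 6-methylhept-5-en-2-one
Product: 27 6-methylhepta-1,5-dien-2-yl triflate
Conditions: LiN(i-Pr)2, THF, −78 °C; PhNTf2
Reagents that add atoms: N-phenylbis(trifluoromethanesulfonimide), FC(F)(F)S(=O)(=O)N(c1ccccc1)S(=O)(=O)C(F)(F)F
Why: Kinetic deprotonation of the methyl ketone at CH3 and O-triflation give the terminal enol triflate.

Step 17
Reactants: 27 6-methylhepta-1,5-dien-2-yl triflate; 28 methyl acrylate
Product: 29 methyl (2E)-8-methyl-4-methylidenenona-2,7-dienoate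
Conditions: Pd(OAc)2 (3 mol %), PPh3, Et3N, DMF, 60 °C
Reagents that add atoms: none
Why: Mizoroki–Heck coupling of an enol triflate with an acrylate; syn insertion and syn β-hydride elimination give the E-dienoate, and the trisubstituted alkene does not take part.

Step 18
Reactants: 29 methyl (2E)-8-methyl-4-methylidenenona-2,7-dienoate
Product: 30 (2E)-8-methyl-4-methylidenenona-2,7-dien-1-ol
Conditions: i-Bu2AlH, CH2Cl2, −78 °C; aq. potassium sodium tartrate
Reagents that add atoms: none
Why: 1,2-Reduction of a conjugated ester to the allylic alcohol by i-Bu2AlH.

Step 19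
Reactants: 30 (2E)-8-methyl-4-methylidenenona-2,7-dien-1-ol
Product: 31 (2E)-1-bromo-8-methyl-4-methylidenenona-2,7-diene
Conditions: CBr4, PPh3, CH2Cl2, 0 °C
Reagents that add atoms: carbon tetrabromide, BrC(Br)(Br)Br
Why: Appel bromination of a primary allylic alcohol by direct displacement, without allylic transposition; the bromide is used at once.

Step 20
Reactants: 31 (2E)-1-bromo-8-methyl-4-methylidenenona-2,7-diene; 32 methyl 2-[bis(2,2,2-trifluoroethoxy)phosphoryl]acetate
Product: 33 methyl (4E)-2-[bis(2,2,2-trifluoroethoxy)phosphoryl]-10-methyl-6-methylideneundeca-4,9-dienoate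
Conditions: NaH, THF–DMF, 0 °C → rt (32 in excess)
Reagents that add atoms: none
Why: C-Alkylation of the stabilised phosphonoacetate anion at the primary carbon of the allylic bromide (direct substitution); excess phosphonate limits dialkylation.

Step 21
Reactants: 25 aldehyde; 33 phosphonate
Product: 34 diester with the (Z)-trisubstituted enoate in the side chain (CO2CH3 cis to the ring-bearing CH2CH2 arm; diene E)
Conditions: KN(SiMe3)2, 18-crown-6, THF, −78 °C
Reagents that add atoms: none
Why: Still–Gennari olefination: the electron-poor trifluoroethyl phosphonate with a dissociated potassium counter-ion eliminates under kinetic control to the Z-enoate. The hindered ring ester and the silyl ethers are unaffected.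

Step 22
Reactants: 34 diester
Product: 35 diol (allylic CH2OH on the side-chain alkene and CH2OH on C1)
Conditions: i-Bu2AlH (excess), CH2Cl2, −78 → 0 °C; aq. potassium sodium tartrate
Reagents that add atoms: none
Why: i-Bu2AlH reduces both esters to primary alcohols, the enoate by 1,2-addition only, so the skipped tetraene stays in place.

Step 23
Reactants: 35 diol
Product: 36 monoacetate (side-chain allylic OAc; C1 CH2OH free)
Conditions: Ac2O (1.1 equiv), pyridine, CH2Cl2, −20 °C
Reagents that add atoms: acetic anhydride, CC(=O)OC(C)=O
Why: Acylation selects the unhindered allylic primary alcohol; the other hydroxyl is neopentylic between two fully substituted carbons and reacts far more slowly.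

Step 24
Reactants: 36 monoacetate
Product: 37 seco aldehyde (C1 bears CHO and the skipped-tetraene chain with the allylic acetate; two TBS ethers, one TES ether)
Conditions: Dess–Martin periodinane, NaHCO3, CH2Cl2, 0 °C → rt
Reagents that add atoms: none
Why: Dess–Martin oxidation of the neopentylic alcohol to a non-enolisable aldehyde; buffered conditions spare the acetate, the silyl ethers and the skipped polyene.

Step 25
Reactants: 37 seco aldehyde
Product: 38 protected spiro cyclopentanol with the complete triene (OH cis to the alkenyl group; both on the face of the C6 methine)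
Conditions: Me2AlCl (2.2 equiv), CH2Cl2, −78 → −40 °C; aq. NaHCO3
Reagents that add atoms: none
Why: Me2AlCl binds the aldehyde oxygen; the carbonyl carbon bonds to the nearer carbon (the CH) of the trisubstituted side-chain alkene while a hydrogen of the doubly allylic CH2 passes to oxygen through a six-membered array (concerted but asynchronous, or through a tertiary cation that loses that proton), the Al–CH3 bond serving as proton scavenger. The closest known reaction type is the Me2AlCl-promoted intramolecular carbonyl-ene (Prins-type) cyclisation of alk-5-enals to 2-alkenylcyclopentanols. The one ring closed is the cyclopentane, formed in a 5-exo mode on the quaternary carbon, whose geminal substitution favours closure. Hydrogen is taken from the doubly allylic CH2 and not from CH2OAc, because that C–H bond is weaker and the acetate deactivates its own methylene; the new alkene therefore forms towards the diene and gives the conjugated triene directly, with the dienyl branch trans to the new ring. The cis relationship of OH and alkenyl group follows from the cis-fused bicyclic ene transition state. The sense relative to the spiro carbon is set by the aldehyde rotamer: the aluminium-bound oxygen points to the side of the C6 methine, away from the fully substituted C2 with its bulky, non-chelating Et3SiO group. The step needs chemoselectivity against the electron-rich ring alkene and against retro-aldol: the formyl group is equatorial in the chair enforced by allylic strain and cannot reach the exocyclic alkene, and the silylated tertiary alcohol cannot fragment. A second equivalent of Lewis acid is used because the acetate binds one.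

Step 26
Reactants: 38 protected spiro cyclopentanol
Product: 39 tetraol monoacetate (all three silyl groups removed, acetate retained)
Conditions: Bu4NF, AcOH (1:1), THF, 0 °C → rt
Reagents that add atoms: none
Why: Fluoride cleaves the two primary TBS ethers and the tertiary TES ether; buffering with acetic acid keeps the medium non-basic so that the acetate neither cleaves nor migrates.

Step 27
Reactants: 39 tetraol monoacetate
Product: 40 enal acetate (E-configured C5=C(CH3)CHO)
Conditions: MnO2 (activated, excess), CH2Cl2, rt
Reagents that add atoms: none
Why: MnO2 oxidises allylic alcohols only; of the four free hydroxyls one is allylic, because the other allylic oxygen is acetylated. The alkene geometry is not touched.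

Step 28
Reactants: 40 enal acetate
Product: 41 target compound CNP0246965.2
Conditions: K2CO3 (0.2 equiv), MeOH, 0 °C
Reagents that add atoms: none
Why: Methoxide-catalysed transesterification removes the acetate; the low temperature and catalytic base are chosen so that the enal is not enolised.

## Compound list

1 | (S)-carvone, (5S)-2-methyl-5-(prop-1-en-2-yl)cyclohex-2-en-1-one | CC1=CC[C@@H](CC1=O)C(C)=C | starting material
2 | trans-2,3-epoxide of carvone (oxirane oxygen anti to isopropenyl) | O=C1C[C@@H](C(C)=C)C[C@@H]2O[C@]12C | intermediate
3 | 2-methyl-5-isopropenylcyclohexane-1,2-diol (C2–OH anti to isopropenyl; C1 epimers) | OC1C[C@@H](C(C)=C)CC[C@]1(C)O | intermediate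
4 | 2-hydroxy-2-methyl-5-isopropenylcyclohexan-1-one (C2–OH anti to isopropenyl) | O=C1C[C@@H](C(C)=C)CC[C@]1(C)O | intermediate
5 | 2-methyl-5-isopropenyl-2-(triethylsilyloxy)cyclohexan-1-one | O=C1C[C@@H](C(C)=C)CC[C@]1(C)O[Si](CC)(CC)CC | intermediate
6 | enol triflate of 5 (C1=C6) | FC(F)(F)S(=O)(=O)OC1=C[C@@H](C(C)=C)CC[C@]1(C)O[Si](CC)(CC)CC | intermediate
7 | methyl 2-methyl-5-isopropenyl-2-(triethylsilyloxy)cyclohex-6-ene-1-carboxylate | COC(=O)C1=C[C@@H](C(C)=C)CC[C@]1(C)O[Si](CC)(CC)CC | intermediate
8 | (3-bromopropoxy)(tert-butyl)dimethylsilane | BrCCCO[Si](C)(C)C(C)(C)C | starting material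
9 | [3-(tert-butyldimethylsilyloxy)propyl]magnesium bromide | Br[Mg]CCCO[Si](C)(C)C(C)(C)C | intermediate
10 | methyl trimethylsilyl ketene acetal of 11 | COC(O[Si](C)(C)C)=C1[C@H](CCCO[Si](C)(C)C(C)(C)C)[C@@H](C(C)=C)CC[C@]1(C)O[Si](CC)(CC)CC | intermediate
11 | methyl 6-[3-(TBS-oxy)propyl]-2-methyl-5-isopropenyl-2-(triethylsilyloxy)cyclohexane-1-carboxylate (C6 chain anti to isopropenyl, syn to C2–OSiEt3; C1 epimers) | COC(=O)C1[C@H](CCCO[Si](C)(C)C(C)(C)C)[C@@H](C(C)=C)CC[C@]1(C)O[Si](CC)(CC)CC | intermediate
12 | methoxy hydroperoxide (isopropenyl of 11 replaced by 1-hydroperoxy-1-methoxyethyl) | COC(=O)C1[C@H](CCCO[Si](C)(C)C(C)(C)C)[C@@H](C(C)(OC)OO)CC[C@]1(C)O[Si](CC)(CC)CC | intermediate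
13 | TEMPO alkoxyamine (C5–O–N of 2,2,6,6-tetramethylpiperidine; C5 epimers) | COC(=O)C1[C@H](CCCO[Si](C)(C)C(C)(C)C)C(ON2C(C)(C)CCCC2(C)C)CC[C@]1(C)O[Si](CC)(CC)CC | intermediate
14 | methyl 6-[3-(TBS-oxy)propyl]-2-methyl-5-oxo-2-(triethylsilyloxy)cyclohexane-1-carboxylate (C6 chain syn to C2–OSiEt3; C1 epimers) | COC(=O)C1[C@H](CCCO[Si](C)(C)C(C)(C)C)C(=O)CC[C@]1(C)O[Si](CC)(CC)CC | intermediate
15 | C4=C5 enol triflate of 14 | COC(=O)C1[C@H](CCCO[Si](C)(C)C(C)(C)C)C(OS(=O)(=O)C(F)(F)F)=CC[C@]1(C)O[Si](CC)(CC)CC | intermediate
16 | isopropenylboronic acid pinacol ester | CC(=C)B1OC(C)(C)C(C)(C)O1 | starting material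
17 | diene ester (C4=C5 ring alkene, isopropenyl on C5) | COC(=O)C1[C@H](CCCO[Si](C)(C)C(C)(C)C)C(C(C)=C)=CC[C@]1(C)O[Si](CC)(CC)CC | intermediate
18 | allylboronate (exocyclic C5=C(CH3)CH2B(pin), CH2B syn to C4) | COC(=O)C1[C@H](CCCO[Si](C)(C)C(C)(C)C)/C(=C(\C)CB2OC(C)(C)C(C)(C)O2)CC[C@]1(C)O[Si](CC)(CC)CC | intermediate
19 | (E)-allylic alcohol (exocyclic C5=C(CH3)CH2OH, CH2OH syn to C4, CH3 syn to C6) | COC(=O)C1[C@H](CCCO[Si](C)(C)C(C)(C)C)/C(=C(\C)CO)CC[C@]1(C)O[Si](CC)(CC)CC | intermediate
20 | TBS ether of 19 | COC(=O)C1[C@H](CCCO[Si](C)(C)C(C)(C)C)/C(=C(\C)CO[Si](C)(C)C(C)(C)C)CC[C@]1(C)O[Si](CC)(CC)CC | intermediate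
21 | allyl bromide | C=CCBr | starting material
22 | quaternary allyl ester (allyl anti to the C6 chain and to C2–OSiEt3; CO2CH3 syn to both) | C=CC[C@]1([C@H](CCCO[Si](C)(C)C(C)(C)C)/C(=C(\C)CO[Si](C)(C)C(C)(C)C)CC[C@]1(C)O[Si](CC)(CC)CC)C(=O)OC | intermediate
23 | B-alkyl-9-borabicyclo[3.3.1]nonane from 22 | C1CCC2CCCC1B2CCC[C@]3([C@H](CCCO[Si](C)(C)C(C)(C)C)/C(=C(\C)CO[Si](C)(C)C(C)(C)C)CC[C@]3(C)O[Si](CC)(CC)CC)C(=O)OC | intermediate
24 | 1-(3-hydroxypropyl) ester | OCCC[C@]1([C@H](CCCO[Si](C)(C)C(C)(C)C)/C(=C(\C)CO[Si](C)(C)C(C)(C)C)CC[C@]1(C)O[Si](CC)(CC)CC)C(=O)OC | intermediate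
25 | 1-(3-oxopropyl) ester (aldehyde) | O=CCC[C@]1([C@H](CCCO[Si](C)(C)C(C)(C)C)/C(=C(\C)CO[Si](C)(C)C(C)(C)C)CC[C@]1(C)O[Si](CC)(CC)CC)C(=O)OC | intermediate
26 | 6-methylhept-5-en-2-one | CC(=O)CCC=C(C)C | starting material
27 | 6-methylhepta-1,5-dien-2-yl triflate | C=C(OS(=O)(=O)C(F)(F)F)CCC=C(C)C | intermediate
28 | methyl acrylate | C=CC(=O)OC | starting material
29 | methyl (2E)-8-methyl-4-methylidenenona-2,7-dienoate | COC(=O)/C=C/C(=C)CCC=C(C)C | intermediate
30 | (2E)-8-methyl-4-methylidenenona-2,7-dien-1-ol | OC/C=C/C(=C)CCC=C(C)C | intermediate
31 | (2E)-1-bromo-8-methyl-4-methylidenenona-2,7-diene | BrC/C=C/C(=C)CCC=C(C)C | intermediate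
32 | methyl 2-[bis(2,2,2-trifluoroethoxy)phosphoryl]acetate | COC(=O)CP(=O)(OCC(F)(F)F)OCC(F)(F)F | starting material
33 | methyl (4E)-2-[bis(2,2,2-trifluoroethoxy)phosphoryl]-10-methyl-6-methylideneundeca-4,9-dienoate | COC(=O)C(C/C=C/C(=C)CCC=C(C)C)P(=O)(OCC(F)(F)F)OCC(F)(F)F | intermediate
34 | diester with (Z)-enoate side chain | C=C(CCC=C(C)C)/C=C/C/C(C(=O)OC)=C/CC[C@]1([C@H](CCCO[Si](C)(C)C(C)(C)C)/C(=C(\C)CO[Si](C)(C)C(C)(C)C)CC[C@]1(C)O[Si](CC)(CC)CC)C(=O)OC | intermediate
35 | diol | C=C(CCC=C(C)C)/C=C/C/C(CO)=C/CC[C@]1([C@H](CCCO[Si](C)(C)C(C)(C)C)/C(=C(\C)CO[Si](C)(C)C(C)(C)C)CC[C@]1(C)O[Si](CC)(CC)CC)CO | intermediate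
36 | monoacetate (allylic OAc, C1 CH2OH) | C=C(CCC=C(C)C)/C=C/C/C(COC(C)=O)=C/CC[C@]1([C@H](CCCO[Si](C)(C)C(C)(C)C)/C(=C(\C)CO[Si](C)(C)C(C)(C)C)CC[C@]1(C)O[Si](CC)(CC)CC)CO | intermediate
37 | seco aldehyde with skipped tetraene chain (key-step precursor) | C=C(CCC=C(C)C)/C=C/C/C(COC(C)=O)=C/CC[C@]1([C@H](CCCO[Si](C)(C)C(C)(C)C)/C(=C(\C)CO[Si](C)(C)C(C)(C)C)CC[C@]1(C)O[Si](CC)(CC)CC)C=O | intermediate
38 | protected spiro cyclopentanol with the complete triene (key-step product) | C=C(/C=C/C=C(\COC(C)=O)[C@@H]1CC[C@]2([C@H](CCCO[Si](C)(C)C(C)(C)C)/C(=C(\C)CO[Si](C)(C)C(C)(C)C)CC[C@]2(C)O[Si](CC)(CC)CC)[C@@H]1O)CCC=C(C)C | intermediate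
39 | tetraol monoacetate | C=C(/C=C/C=C(\COC(C)=O)[C@@H]1CC[C@]2([C@H](CCCO)/C(=C(\C)CO)CC[C@]2(C)O)[C@@H]1O)CCC=C(C)C | intermediate
40 | enal acetate | C=C(/C=C/C=C(\COC(C)=O)[C@@H]1CC[C@]2([C@H](CCCO)/C(=C(\C)C=O)CC[C@]2(C)O)[C@@H]1O)CCC=C(C)C | intermediate
41 | CNP0246965.2 | C=C(/C=C/C=C(\CO)[C@@H]1CC[C@]2([C@H](CCCO)/C(=C(\C)C=O)CC[C@]2(C)O)[C@@H]1O)CCC=C(C)C | target

## Step count and least certain steps

Total: 28 steps. Longest linear sequence: 23 steps (steps 1–15 and 21–28, from 1 to 41); the side-chain branch (steps 16–20) has 5 steps.

**Step 25 (key step).** The most likely failures are capture of the tertiary cation by chloride in place of proton loss, proton loss towards the acetoxymethyl group, or erosion of the facial preference if the Lewis acid bridges the aldehyde and the silyloxy oxygen. The acetate may also ionise once the triene has formed, because the resulting cation is highly delocalised. Fallback from 37: run the closure as a stepwise Prins reaction with SnCl4 in CH2Cl2 at −78 °C, which should give the tertiary chloride, the chloro-alcohol of the cyclised skeleton F1. Dehydrochlorination of F1 with DBU in warm toluene should then remove the doubly allylic, most acidic hydrogen and form the triene, rejoining the route at 38.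

**Step 11.** The hindered, 2,3-disubstituted diene may bind nickel poorly, which would lead to 1,2-hydroboration of the isopropenyl unit or to incomplete regiocontrol between the two diene termini. Fallback from 14: CeCl3-promoted addition of isopropenylmagnesium bromide to the C5 ketone should give the tertiary allylic alcohol F2. A Ph3SiOReO3-catalysed 1,3-transposition in Et2O would then move the hydroxyl to the primary terminus through a chair transition state that keeps the bulkier C6 arm equatorial, hence CH2OH on the C4 side; any minor geometric isomer would be removed by chromatography. This rejoins the route at 19.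

**Step 13.** Deprotonation of the hindered C1–H may be slow, and the enolate may expel the C2 triethylsilanolate before it is allylated; incomplete facial control is a lesser risk. Fallback from 20: generate the enolate with KN(SiMe3)2 in the presence of Me3SiCl at −78 °C so that it is silylated as it forms, giving the trimethylsilyl ketene acetal F3. Allylation of F3 with allyl methyl carbonate under Pd2(dba)3/dppe catalysis (a neutral π-allyl electrophile) should then deliver 22 from the same open face.

**Step 8.** The radical sequence may stall at the hydroperoxide, or the C5 radical may be reduced instead of trapped, giving the deoxygenated ring. Fallback from 11 by classical degradation: ozonolysis with Me2S work-up to the methyl ketone F4, Baeyer–Villiger oxidation with mCPBA to the C5 acetate F5 (ring carbon migrates with retention), methanolysis with K2CO3 in MeOH at 0 °C to the C5 alcohol F6, and immediate Dess–Martin oxidation, rejoining the route at 14.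

## Further compounds

F1 | step 25 | tertiary chloride of the cyclised skeleton (chloro-alcohol; chloride on the side-chain carbon bearing CH2OAc) | C=C(CCC=C(C)C)/C=C/CC(Cl)(COC(C)=O)[C@@H]1CC[C@]2([C@H](CCCO[Si](C)(C)C(C)(C)C)/C(=C(\C)CO[Si](C)(C)C(C)(C)C)CC[C@]2(C)O[Si](CC)(CC)CC)[C@@H]1O
F2 | step 11 | tertiary allylic alcohol (C5 hydroxyl and isopropenyl; C5 epimers) | COC(=O)C1[C@H](CCCO[Si](C)(C)C(C)(C)C)C(O)(C(C)=C)CC[C@]1(C)O[Si](CC)(CC)CC
F3 | step 13 | methyl trimethylsilyl ketene acetal of 20 | COC(O[Si](C)(C)C)=C1[C@H](CCCO[Si](C)(C)C(C)(C)C)/C(=C(\C)CO[Si](C)(C)C(C)(C)C)CC[C@]1(C)O[Si](CC)(CC)CC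
F4 | step 8 | C5 methyl ketone (acetyl in place of isopropenyl) | COC(=O)C1[C@H](CCCO[Si](C)(C)C(C)(C)C)[C@@H](C(C)=O)CC[C@]1(C)O[Si](CC)(CC)CC
F5 | step 8 | C5 acetate | COC(=O)C1[C@H](CCCO[Si](C)(C)C(C)(C)C)[C@@H](OC(C)=O)CC[C@]1(C)O[Si](CC)(CC)CC
F6 | step 8 | C5 alcohol | COC(=O)C1[C@H](CCCO[Si](C)(C)C(C)(C)C)[C@@H](O)CC[C@]1(C)O[Si](CC)(CC)CC
A1 | alternative 1 | spiro-fused octalin with the temporary methylcyclohexene (Diels–Alder adduct) | C1CC[C@]2([C@@H]3CCC=C(C)[C@H]3CC[C@]2(C)O[Si](CC)(CC)CC)[C@@H]1O[Si](C)(C)C(C)(C)C
A2 | alternative 1 | 1,7,9-decatriene precursor (1-vinylcyclopentane with TBS-oxy group and the silyloxy-bearing dienyl chain) | C1CC[C@](C=C)([C@@H]1O[Si](C)(C)C(C)(C)C)[C@@](C)(O[Si](CC)(CC)CC)CC/C=C(\C)C=C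
A3 | alternative 2 | spiro[4.5]decane ketol diketone | O=C1CCC[C@]12[C@H](CCCO[Si](C)(C)C(C)(C)C)C(=O)CC[C@]2(C)O
A4 | alternative 2 | 2-substituted cyclopent-2-enone with pendant 1,4-diketone chain | O=C1CCC=C1[C@H](CCCO[Si](C)(C)C(C)(C)C)C(=O)CCC(C)=O
A5 | alternative 3 | cis-fused oxasilolane ketone with the quaternary carbon | COc1ccc(COCCC[C@@]23C[Si](C)(C)O[C@@]3(C)CCC(=O)[C@H]2CCCO[Si](C)(C)C(C)(C)C)cc1
A6 | alternative 3 | bromomethylsilyl ether of the tetrasubstituted cyclohexenone | COc1ccc(COCCCC2=C(CCCO[Si](C)(C)C(C)(C)C)C(=O)CC[C@]2(C)O[Si](C)(C)CBr)cc1
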